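**Assumption:** The SMILES is read in germacrane numbering. C1 is the furanone C=O, C2 the furanone CH, C3 the furanone O–C=, C4 the methyl-bearing alkene carbon and C5 the alkene CH. C6 is the ester-bearing CH, C7 the ring-fusion CH, C8 the lactone O–CH, C9 the CH2 and C10 the quaternary O–C(CH3). C11, C12 and C13 are the α-carbon, the carbonyl and the exocyclic CH2 of the lactone. C14 and C15 are the methyls on C10 and C4. On this reading the target is 6S,7R,8S,10R, with a Z C4=C5 bond and a (Z)-2-methylbut-2-enoate (angelate) on O6.

## Analysis of the target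

Target 26 has three rings. Ring A is the ten-membered carbocycle C1–C10. Ring B is a 3(2H)-furanone (O10, C10, C1, C2, C3) that bridges C3 and C10. Ring C is an α-methylene-γ-butyrolactone (O8, C8, C7, C11, C12) fused at C7–C8.

C6, C7 and C8 are contiguous stereocentres. O6 and O8 are 1,3-anti, and C11 is anti to O6 and syn to O8, which puts H7 and H8 trans on ring C. The fourth centre, quaternary C10, is insulated by C9 and carries O10 syn to O8.

The C4=C5 bond is trisubstituted, Z and conjugated with ring B, so no acyclic precursor supports its geometry.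

Several groups are sensitive:
- The C11=C13 methylene is a Michael acceptor.
- The angelate drifts from Z to E once its acyl carbon is activated.
- Ring B is a vinylogous ester.
- A free O6–H next to a Z-configured C3 ester collapses to a butenolide.

The hard part is a strained, bridged medium ring that an end-to-end closure must build against entropy and transannular strain while four stereocentres and the Z alkene are held.

The feature that invites the key move is this. Ring B is a dehydrated α'-hydroxy-1,3-diketone (C1, C2, C3 plus O10), so C3 is an acyl carbon, and it lies 1,6 across ring A from C8, whose O8 is an alcohol oxygen. C3 can therefore be parked on O8 as a seven-membered lactone (O8, C3, C4, C5, C6, C7, C8) and then handed over to C2.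

## Retrosynthetic reasoning

**O6–acyl bond.** 26 is cut at the ester bond into alcohol 23 and acid 24. The angelate is the group most easily damaged, and in any basic step it would be a second acyl donor next to O8. It therefore goes on last. The forward reaction must acylate a hindered allylic alcohol without changing the geometry of 24.

**C2–C3, O10–C3 and O8–C12 (key disconnection).** Three bonds of 23 are cut together, and C3 is reconnected to O8. This leads through the monocyclic ten-membered diketone 22 to the seven-membered lactone 21.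
- The cut is placed here because C2–C3 is the only ring-A bond that a Claisen-type acyl transfer can make with an oxygen of the target (O8) as the leaving group.
- The gain is large. Three rings shrink to one easily made ring, no macrocyclisation remains, the Z alkene becomes an endocyclic alkene of a seven-membered ring, and all four stereocentres sit on a conventional chain.
- The forward reaction has three tasks: move C3 from O8 to the C2 enolate, which expands the ring from seven to ten members; let O10 close ring B; and let the freed O8 close ring C.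

**C12 oxidation level.** The acrylic acid of 21 is traced through allylic alcohol 20 to the isopropenyl group of 19. A Michael acceptor would not survive the thiolate, samarium and ruthenium steps, whereas an isopropenyl group is inert to all of them.

**C4=C5.** 19 is opened at the alkene to diene ester 18. Metathesis in a seven-membered ring can only give the Z alkene, so the geometry problem disappears.

**O8–C3 and C6–H.** 18 comes from alcohol 17, and 17 from hydroxy enone 15 and aldehyde 16. One Evans–Tishchenko event sets C6 anti to O8, puts C3, C4 and C15 on O8, and leaves only O6 free. The two oxygens are thus told apart without a protecting-group exchange.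

**C5–C6.** 15 is cut at the acyl–alkenyl bond into thioester 13 and boronic acid 14, and 13 comes from imide 12. A neutral acyl cross-coupling is chosen because the C1 ketone is already present and excludes Grignard and hydride reagents.

**C7–C8.** 12 is cut into imide 11 (from 9 and 10) and aldehyde 8. This union of the two halves sets C7 and C8 together and creates the isopropenyl group by deconjugation.

**C9–C10 and C1–C2.** 8 goes back through 7 and 6 to dioxolanone 5, to 3 and 4, and finally to 1 and 2. Quaternary C10 is taken from lactic acid by alkylation with retention, and C2 arrives as a methyl nucleophile.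

## Alternatives that were turned down

**Alternative 1:** The textbook cut is C4=C5 of ring A, made by ring-closing metathesis of tetraene A1, which already carries rings B and C.
- The closure joins a 1,1-disubstituted, electron-poor isopropenyl group on ring B to an allylic ester vinyl group, and it forms a ten-membered bridged ring end to end.
- A ten-membered ring does not enforce Z.
- The exocyclic C11=C13 methylene is a competing site for the ruthenium carbene and would need masking, which costs steps.
- This step closes only one ring and sets nothing else.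

**Alternative 2:** The cut is C7–C8, made by intramolecular Barbier or Nozaki–Hiyama–Kishi allylation (zinc or CrCl2) of bromo ester aldehyde A2, with lactonisation in the same pot.
- It would form ring A and ring C and set C7 and C8.
- The closed transition state of such a Z-configured 2-(bromomethyl)enoate leads by preference to the syn adduct, which is a cis lactone, while 26 needs H7 and H8 trans.
- The aldehyde face would be ruled only by remote C6 and C10.
- A2 needs the Z dienone built without ring support.
- The closure is still an end-to-end medium-ring formation.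

**Alternative 3:** The cut is C9–C10, made by dearomatising alkylation of the planar 3-oxidofuran derived from iodide A3 (both C10 epimers).
- The step would be stereoconvergent at C10 and would close ring A.
- The ambident enolate can react at oxygen.
- The enolate is a Michael donor towards C13 of ring C.
- The iodide is β to the O8 acyloxy group and is prone to elimination.
- Nothing in the structure predicts which furan face the six-atom tether reaches.
- The Z alkene again has to be made in an open chain.

Key step: step 15

## Route

Step 1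
Reactants: 1 (S)-lactic acid; 2 pivalaldehyde
Product: 3 (2S,5S)-2-tert-butyl-5-methyl-1,3-dioxolan-4-one (cis)
Conditions: p-TsOH (cat.), pentane, reflux, Dean–Stark; crystallisation of the cis isomer
Reagents that add atoms: none
Why: Acid-catalysed acetalisation of an α-hydroxy acid; the cis-dioxolanone should be the major, crystalline isomer, and its acetal centre stores the lactate configuration (self-regeneration of stereocentres).

Step 2
Reactants: 3 (2S,5S)-2-tert-butyl-5-methyl-1,3-dioxolan-4-one; 4 allyl bromide
Product: 5 (2S,5R)-2-tert-butyl-5-methyl-5-(prop-2-enyl)-1,3-dioxolan-4-one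
Conditions: LiN(iPr)2, THF, −78 °C; then 4, −78 → −30 °C
Reagents that add atoms: none
Why: Enolate alkylation with an allylic halide; the planar enolate is attacked anti to the tert-butyl group, so allyl replaces H with overall retention and sets quaternary C10 (R).

Step 3
Reactants: 5 (2S,5R)-2-tert-butyl-5-methyl-5-(prop-2-enyl)-1,3-dioxolan-4-one
Product: 6 (3R)-3-hydroxy-3-methylhex-5-en-2-one
Conditions: MeLi (1.0 equiv), THF, −78 °C; aqueous work-up
Reagents that add atoms: methyllithium [Li]C
Why: 1,2-Addition of one equivalent of an organolithium to the lactone carbonyl gives a tetrahedral alkoxide that should persist at low temperature; work-up releases the methyl ketone (C1, C2) and the free O10–H, and C10 is not touched.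

Step 4
Reactants: 6 (3R)-3-hydroxy-3-methylhex-5-en-2-one
Product: 7 (3R)-3-methyl-3-(triethylsilyloxy)hex-5-en-2-one
Conditions: TESOTf, 2,6-lutidine, CH2Cl2, −78 → 0 °C
Reagents that add atoms: triethylsilyl triflate CC[Si](CC)(CC)OS(=O)(=O)C(F)(F)F
Why: Silyl triflate silylation of a hindered tertiary alcohol; the ether later blocks the α-ketol shift that would scramble C10.

Step 5
Reactants: 7 (3R)-3-methyl-3-(triethylsilyloxy)hex-5-en-2-one
Product: 8 (3R)-3-methyl-4-oxo-3-(triethylsilyloxy)pentanal
Conditions: O3, CH2Cl2, −78 °C; PPh3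
Reagents that add atoms: ozone [O-][O+]=O
Why: Ozonolysis with reductive work-up of the only alkene gives the C8 aldehyde.

Step 6
Reactants: 9 (R)-4-benzyl-1,3-oxazolidin-2-one; 10 3-methylbut-2-enoyl chloride
Product: 11 (R)-4-benzyl-3-(3-methylbut-2-enoyl)-1,3-oxazolidin-2-one
Conditions: n-BuLi, THF, −78 °C; then 10
Reagents that add atoms: none
Why: N-Acylation of the lithiated oxazolidinone, a standard imide synthesis.

Step 7
Reactants: 11 (R)-4-benzyl-3-(3-methylbut-2-enoyl)-1,3-oxazolidin-2-one; 8 (3R)-3-methyl-4-oxo-3-(triethylsilyloxy)pentanal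
Product: 12 (R)-4-benzyl-3-[(2R,3S,5R)-3-hydroxy-5-methyl-6-oxo-2-(prop-1-en-2-yl)-5-(triethylsilyloxy)heptanoyl]-1,3-oxazolidin-2-one
Conditions: Bu2BOTf, Et3N, CH2Cl2, −78 → 0 °C; 8, −78 °C; pH 7 buffer, MeOH, H2O2
Reagents that add atoms: none
Why: Evans syn aldol with deconjugation: soft enolisation of 11 removes a γ-hydrogen, and the Z-boron dienolate reacts at its α-carbon through a Zimmerman–Traxler chair; the benzyl group of the (R)-auxiliary fixes the face, so C7 and C8 are set together (syn) and the isopropenyl group (C11–C13) is formed; the aldehyde reacts in preference to the hindered C1 ketone.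

Step 8
Reactants: 12 aldol imide
Product: 13 S-ethyl (2R,3S,5R)-3-hydroxy-5-methyl-6-oxo-2-(prop-1-en-2-yl)-5-(triethylsilyloxy)heptanethioate
Conditions: EtSH, n-BuLi, THF, 0 °C
Reagents that add atoms: ethanethiol CCS
Why: Thiolate cleavage of the exocyclic imide carbonyl; the weakly basic nucleophile should cause neither retro-aldol cleavage nor migration of the β,γ-alkene, and the auxiliary is recovered.

Step 9
Reactants: 13 thioester; 14 (E)-prop-1-enylboronic acid
Product: 15 (3R,5S,6R,8E)-5-hydroxy-3-methyl-6-(prop-1-en-2-yl)-3-(triethylsilyloxy)dec-8-ene-2,7-dione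
Conditions: Pd2(dba)3 (cat.), P(2-furyl)3, copper thiophene-2-carboxylate (CuO2C-C4H3S, 1.5 equiv), THF, 50 °C
Reagents that add atoms: none
Why: Liebeskind–Srogl acyl cross-coupling: zerovalent palladium inserts into the C–S bond, and the monovalent copper carboxylate takes up the thiolate and activates the boronic acid; the neutral medium tolerates the C1 ketone, the free O8–H and the epimerisable C7.

Step 10
Reactants: 15 hydroxy enone; 16 methacrolein
Product: 17 (3R,5S,6S,7S,8E)-7-hydroxy-3-methyl-2-oxo-6-(prop-1-en-2-yl)-3-(triethylsilyloxy)dec-8-en-5-yl 2-methylprop-2-enoate (O8 methacrylate, O6–H free, O6/O8 anti)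
Conditions: SmI2 (0.3 equiv, premixed with 16), 16 (8 equiv), THF, −10 °C
Reagents that add atoms: none
Why: Evans–Tishchenko reduction: trivalent samarium holds the O8 hemiacetal of 16 and the C6 ketone in a chair, and the intramolecular hydride shift sets C6 anti to O8; the same event turns 16 into the O8 methacrylate (C3, C4, C15), so O6 and O8 are differentiated without a protecting-group exchange.

Step 11
Reactants: 17 hydroxy ester
Product: 18 (3R,5S,6R,7S,8E)-7-(tert-butyldimethylsilyloxy)-3-methyl-2-oxo-6-(prop-1-en-2-yl)-3-(triethylsilyloxy)dec-8-en-5-yl 2-methylprop-2-enoate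
Conditions: TBSOTf, 2,6-lutidine, CH2Cl2, −78 °C
Reagents that add atoms: tert-butyldimethylsilyl triflate CC(C)(C)[Si](C)(C)OS(=O)(=O)C(F)(F)F
Why: Fast low-temperature silylation should outrun 1,3-acyl migration; the ether keeps O6 from attacking C3 once the Z enoate exists.

Step 12
Reactants: 18 diene ester
Product: 19 (5S,6R,7S)-5-(tert-butyldimethylsilyloxy)-3-methyl-7-[(2R)-2-methyl-3-oxo-2-(triethylsilyloxy)butyl]-6-(prop-1-en-2-yl)-6,7-dihydro-5H-oxepin-2-one (the three ring substituents cis)
Conditions: second-generation Hoveyda–Grubbs catalyst (5 mol %), toluene (2 mM), 80 °C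
Reagents that add atoms: none
Why: Ring-closing metathesis of a methacrylate onto an allylic alkene; the carbene loads on the propenyl group and closes the seven-membered ring, whose size forces the Z C4=C5 bond; closure onto the isopropenyl group would need a cyclobutene.

Step 13
Reactants: 19 oxepinone
Product: 20 the oxepinone of 19 with a 3-hydroxyprop-1-en-2-yl group in place of isopropenyl (C12–OH)
Conditions: SeO2 (0.3 equiv), t-BuOOH, CH2Cl2, 0 °C → rt
Reagents that add atoms: selenium dioxide O=[Se]=O (oxygen carrier); tert-butyl hydroperoxide CC(C)(C)OO (terminal oxidant)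
Why: Allylic oxidation by an ene reaction and [2,3] shift; the isopropenyl group is the only electron-rich alkene, and its CH3 reacts in preference to the tertiary C7–H; any enal formed converges in step 14.

Step 14
Reactants: 20 allylic alcohol
Product: 21 2-[(5S,6R,7S)-5-(tert-butyldimethylsilyloxy)-3-methyl-7-[(2R)-2-methyl-3-oxo-2-(triethylsilyloxy)butyl]-2-oxo-2,5,6,7-tetrahydrooxepin-6-yl]prop-2-enoic acid
Conditions: TEMPO (cat.), NaClO2, NaOCl (cat.), MeCN/phosphate buffer pH 6.7, 35 °C
Reagents that add atoms: sodium chlorite [Na+].[O-]Cl=O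
Why: Oxoammonium oxidation to the enal and chlorite oxidation to the acid in one pot; near-neutral conditions spare the silyl ethers, the lactone and the ketone.

Step 15
Reactants: 21 oxepinone acid
Product: 23 (4Z,6S,7S,8S,10R)-6-hydroxy-1-oxo-3,10-epoxygermacra-2,4,11(13)-trien-12,8-olide, via cyclodecenedione acid 22 (not isolated)
Conditions: KN(SiMe3)2 (2.2 equiv), THF (5 mM), −78 → 0 °C; AcOH; extractive work-up; crude 22 in MeCN, 48 % aq. HF, 0 °C → rt
Reagents that add atoms: none
Why: Proposed new method: The first equivalent of base turns C12O2H into an inert carboxylate (neither Michael acceptor nor acyl acceptor), and the second deprotonates the only α-CH of the C1 ketone, the C2 methyl group. The C2 enolate adds to the lactone carbonyl C3 in a 7-exo-trig mode to give the alkoxide of an 11-oxabicyclo[4.4.1]undecane hemiketal, whose C3–O8 bond then breaks, so ring A (C1–C10) is released by ring expansion and not closed end to end. Proton transfer from the new C1–C2–C3 diketone to the O8 alkoxide gives the stabilised diketonate of 22, the sink that drives every Claisen condensation. The closest known reaction types are the Baker–Venkataraman O-to-C acyl migration and the crossed Claisen condensation of ketone enolates with esters; what is new is its use on an aliphatic seven-membered lactone so that a medium carbocycle results. In acid O8–H closes ring C on C12 (5-exo-trig), loss of the triethylsilyl group lets O10 add to C3 (5-exo-trig) and dehydration gives ring B, a regiochemistry favoured by the allyl-stabilised oxocarbenium ion at C3 and by capture of O8 in ring C, and HF finally frees O6. No stereocentre is formed or touched: C6, C7, C8 and C10 come from 21, and the Z C4=C5 bond is inherited from the seven-membered ring. The step needs enolisation at C2 rather than γ-deprotonation at C6 (kinetic acidity of the methyl ketone, low temperature) and attack at C3 only, which the seven-membered trajectory secures, while the silyl groups on O6 and O10 exclude butenolide formation and an α-ketol shift at C10.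

Step 16
Reactants: 23 C6 alcohol; 24 angelic acid, (Z)-2-methylbut-2-enoic acid
Product: 26 (4Z,6S,7R,8S,10R)-6-angeloyloxy-1-oxo-3,10-epoxygermacra-2,4,11(13)-trien-12,8-olide (CNP0293168.1), via mixed anhydride 25 (not isolated)
Conditions: 24, 2,4,6-trichlorobenzoyl chloride, Et3N, toluene, rt; then 23, 80 °C
Reagents that add atoms: 2,4,6-trichlorobenzoyl chloride O=C(Cl)c1c(Cl)cc(Cl)cc1Cl (its atoms are kept only in 25)
Why: Yamaguchi-type esterification through the mixed anhydride without a nucleophilic catalyst, the variant that avoids the addition–elimination path responsible for Z to E drift; C6 reacts with retention because only the O–H bond is broken.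

## Compound list

The CIP descriptor at C7 switches between R and S with the substituents on O6 and O8. The spatial arrangement stays constant.

1 | (S)-lactic acid | C[C@H](O)C(=O)O | starting material
2 | pivalaldehyde | CC(C)(C)C=O | starting material
3 | (2S,5S)-2-tert-butyl-5-methyl-1,3-dioxolan-4-one | C[C@@H]1O[C@H](C(C)(C)C)OC1=O | intermediate
4 | allyl bromide | C=CCBr | starting material
5 | (2S,5R)-2-tert-butyl-5-methyl-5-(prop-2-enyl)-1,3-dioxolan-4-one | C=CC[C@@]1(C)O[C@H](C(C)(C)C)OC1=O | intermediate
6 | (3R)-3-hydroxy-3-methylhex-5-en-2-one | C=CC[C@@](C)(O)C(C)=O | intermediate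
7 | (3R)-3-methyl-3-(triethylsilyloxy)hex-5-en-2-one | C=CC[C@@](C)(O[Si](CC)(CC)CC)C(C)=O | intermediate
8 | (3R)-3-methyl-4-oxo-3-(triethylsilyloxy)pentanal | O=CC[C@@](C)(O[Si](CC)(CC)CC)C(C)=O | intermediate
9 | (R)-4-benzyl-1,3-oxazolidin-2-one | O=C1N[C@H](Cc2ccccc2)CO1 | starting material
10 | 3-methylbut-2-enoyl chloride | CC(C)=CC(=O)Cl | starting material
11 | (R)-4-benzyl-3-(3-methylbut-2-enoyl)-1,3-oxazolidin-2-one | CC(C)=CC(=O)N1C(=O)OC[C@H]1Cc1ccccc1 | intermediate
12 | (R)-4-benzyl-3-[(2R,3S,5R)-3-hydroxy-5-methyl-6-oxo-2-(prop-1-en-2-yl)-5-(triethylsilyloxy)heptanoyl]-1,3-oxazolidin-2-one | O=C(N1C(=O)OC[C@H]1Cc1ccccc1)[C@H](C(C)=C)[C@@H](O)C[C@@](C)(O[Si](CC)(CC)CC)C(C)=O | intermediate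
13 | S-ethyl (2R,3S,5R)-3-hydroxy-5-methyl-6-oxo-2-(prop-1-en-2-yl)-5-(triethylsilyloxy)heptanethioate | CCSC(=O)[C@H](C(C)=C)[C@@H](O)C[C@@](C)(O[Si](CC)(CC)CC)C(C)=O | intermediate
14 | (E)-prop-1-enylboronic acid | C/C=C/B(O)O | starting material
15 | (3R,5S,6R,8E)-5-hydroxy-3-methyl-6-(prop-1-en-2-yl)-3-(triethylsilyloxy)dec-8-ene-2,7-dione | C/C=C/C(=O)[C@H](C(C)=C)[C@@H](O)C[C@@](C)(O[Si](CC)(CC)CC)C(C)=O | intermediate
16 | methacrolein | C=C(C)C=O | starting material
17 | (3R,5S,6S,7S,8E)-7-hydroxy-3-methyl-2-oxo-6-(prop-1-en-2-yl)-3-(triethylsilyloxy)dec-8-en-5-yl 2-methylprop-2-enoate | C/C=C/[C@H](O)[C@H](C(C)=C)[C@@H](OC(=O)C(C)=C)C[C@@](C)(O[Si](CC)(CC)CC)C(C)=O | intermediate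
18 | (3R,5S,6R,7S,8E)-7-(tert-butyldimethylsilyloxy)-3-methyl-2-oxo-6-(prop-1-en-2-yl)-3-(triethylsilyloxy)dec-8-en-5-yl 2-methylprop-2-enoate | C/C=C/[C@H](O[Si](C)(C)C(C)(C)C)[C@H](C(C)=C)[C@@H](OC(=O)C(C)=C)C[C@@](C)(O[Si](CC)(CC)CC)C(C)=O | intermediate
19 | (5S,6R,7S)-5-(tert-butyldimethylsilyloxy)-3-methyl-7-[(2R)-2-methyl-3-oxo-2-(triethylsilyloxy)butyl]-6-(prop-1-en-2-yl)-6,7-dihydro-5H-oxepin-2-one | CC1=C[C@H](O[Si](C)(C)C(C)(C)C)[C@H](C(C)=C)[C@H](C[C@@](C)(O[Si](CC)(CC)CC)C(C)=O)OC1=O | intermediate
20 | (5S,6R,7S)-5-(tert-butyldimethylsilyloxy)-6-(3-hydroxyprop-1-en-2-yl)-3-methyl-7-[(2R)-2-methyl-3-oxo-2-(triethylsilyloxy)butyl]-6,7-dihydro-5H-oxepin-2-one | CC1=C[C@H](O[Si](C)(C)C(C)(C)C)[C@H](C(=C)CO)[C@H](C[C@@](C)(O[Si](CC)(CC)CC)C(C)=O)OC1=O | intermediate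
21 | 2-[(5S,6R,7S)-5-(tert-butyldimethylsilyloxy)-3-methyl-7-[(2R)-2-methyl-3-oxo-2-(triethylsilyloxy)butyl]-2-oxo-2,5,6,7-tetrahydrooxepin-6-yl]prop-2-enoic acid | CC1=C[C@H](O[Si](C)(C)C(C)(C)C)[C@H](C(=C)C(=O)O)[C@H](C[C@@](C)(O[Si](CC)(CC)CC)C(C)=O)OC1=O | intermediate
22 | (4Z,6S,7R,8S,10R)-6-(tert-butyldimethylsilyloxy)-8-hydroxy-1,3-dioxo-10-(triethylsilyloxy)germacra-4,11(13)-dien-12-oic acid (not isolated) | O=C1CC(=O)/C(C)=C\[C@H](O[Si](C)(C)C(C)(C)C)[C@H](C(=C)C(=O)O)[C@@H](O)C[C@@]1(C)O[Si](CC)(CC)CC | intermediate
23 | (4Z,6S,7S,8S,10R)-6-hydroxy-1-oxo-3,10-epoxygermacra-2,4,11(13)-trien-12,8-olide | C=C1C(=O)O[C@H]2C[C@@]3(C)OC(=CC3=O)/C(C)=C\[C@H](O)[C@H]12 | intermediate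
24 | angelic acid, (Z)-2-methylbut-2-enoic acid | C/C=C(/C)C(=O)O | starting material
25 | angelic 2,4,6-trichlorobenzoic anhydride (not isolated) | C/C=C(/C)C(=O)OC(=O)c1c(Cl)cc(Cl)cc1Cl | intermediate
26 | (4Z,6S,7R,8S,10R)-6-angeloyloxy-1-oxo-3,10-epoxygermacra-2,4,11(13)-trien-12,8-olide (CNP0293168.1) | C=C1C(=O)O[C@H]2C[C@@]3(C)OC(=CC3=O)/C(C)=C\[C@H](OC(=O)/C(C)=C\C)[C@H]12 | target

## Step count and least certain steps

Total step count: 16. Longest linear sequence: 15 (steps 1–5 and 7–16). Step 6 runs in parallel.

**Step 15 (key step, proposed new method).**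
- *Most likely failure.* The tetrahedral intermediate may revert, because the ketone enolate leaves more easily than the secondary alkoxide, so the expansion depends on the final proton transfer. A slow forward collapse would leave time for γ-deprotonation at C6 (loss of configuration, deconjugation of the lactone), for acyl exchange with the neighbouring carboxylate, or for intermolecular condensation.
- *Fallback.* It uses known chemistry only: C2–C3 is made intermolecularly and ring A is closed at C4=C5. It sets out from 18. Methanolysis of the methacrylate (K2CO3, MeOH) gives the C8 alcohol F1, and TESOTf/2,6-lutidine gives the bis(triethylsilyl) ether F2. Kinetic enolisation (LiN(SiMe3)2, THF, −78 °C) and C-acylation with 1-methacryloylbenzotriazole (crossed Claisen) give the acyclic 1,3-diketone F3. Aqueous acid (p-TsOH, THF/H2O) removes both triethylsilyl groups and cyclodehydrates to the 5-isopropenylfuranone F4. Ring-closing metathesis at high dilution (second-generation Hoveyda–Grubbs catalyst, toluene, 100 °C) closes ring A to the bicyclic alcohol F5. SeO2/t-BuOOH gives the diol F6, and MnO2 oxidises it through the lactol to the silylated lactone F7. Aqueous HF in MeCN brings the sequence back to 23.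

**Step 10.**
- *Most likely failure.* Hemiacetal formation and hydride transfer from a conjugated aldehyde may be slow. Retro-aldol cleavage, oxa-Michael addition of O8–H to the enone, or later O8-to-O6 acyl migration could then compete.
- *Fallback.* Reduction and differentiation are separated. It sets out from 15. Hydroxyl-directed reduction with Me4NBH(OAc)3 (MeCN/AcOH, −30 °C) gives the anti diol F8. The less hindered allylic hydroxyl is silylated (TBSCl, imidazole, DMF, 0 °C) to the C8 alcohol F1. Methacrylic anhydride/DMAP returns to 18.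

**Step 13.**
- *Most likely failure.* Low conversion, over-oxidation, or competing oxidation at the C2 methyl ketone by the selenium reagent.
- *Fallback.* Electrophilic chlorination replaces oxygen transfer. It sets out from 19. Ene-type chlorination with Ca(OCl)2 and solid CO2 (CH2Cl2/H2O) gives the allylic chloride F9. Amine N-oxide oxidation (N-methylmorpholine N-oxide, MeCN) gives the enal F10. Pinnick oxidation (NaClO2, NaH2PO4, 2-methylbut-2-ene) returns to 21.

**Step 16.**
- *Most likely failure.* Z to E isomerisation of the activated angeloyl unit during a slow acylation of the hindered allylic alcohol, or amine-induced damage to the methylene lactone at 80 °C.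
- *Fallback.* The Z alkene is built on the ester instead of being carried through an activation. It sets out from 23. Carbodiimide coupling with but-2-ynoic acid gives the but-2-ynoate F11. Syn hydrostannation (Bu3SnH, Pd(PPh3)4) gives the α-stannyl enoate F12. Stille methylation (MeI, Pd2(dba)3, P(o-tol)3, CuCl, K2CO3, DMF) with retention returns to 26.

**Step 3.**
- *Most likely failure.* Early collapse of the tetrahedral adduct, followed by a second addition of the organolithium or by aldol reaction with the released aldehyde.
- *Fallback.* The acyl group passes through an amide that stops at the ketone. It sets out from 5. MeNH(OMe)·HCl/i-PrMgCl opens the dioxolanone to the hydroxy Weinreb amide F13. TESOTf/2,6-lutidine gives the silyl ether F14. MeMgBr (THF, 0 °C) returns to 7.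

## Further compounds

F1 | step 15 | C8 alcohol (O6 TBS, O10 TES, C1 ketone, propenyl and isopropenyl groups) | C/C=C/[C@H](O[Si](C)(C)C(C)(C)C)[C@H](C(C)=C)[C@@H](O)C[C@@](C)(O[Si](CC)(CC)CC)C(C)=O
F2 | step 15 | O8,O10-bis(triethylsilyl) ether of F1 | C/C=C/[C@H](O[Si](C)(C)C(C)(C)C)[C@H](C(C)=C)[C@@H](O[Si](CC)(CC)CC)C[C@@](C)(O[Si](CC)(CC)CC)C(C)=O
F3 | step 15 | acyclic 1,3-diketone from C-methacryloylation at C2 | C/C=C/[C@H](O[Si](C)(C)C(C)(C)C)[C@H](C(C)=C)[C@@H](O[Si](CC)(CC)CC)C[C@@](C)(O[Si](CC)(CC)CC)C(=O)CC(=O)C(C)=C
F4 | step 15 | 5-isopropenyl-3(2H)-furanone with free O8–H | C/C=C/[C@H](O[Si](C)(C)C(C)(C)C)[C@H](C(C)=C)[C@@H](O)C[C@@]1(C)OC(C(C)=C)=CC1=O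
F5 | step 15 | bicyclic alcohol (rings A and B closed, isopropenyl at C7) | O[C@H]1C[C@@]2(C)OC(=CC2=O)/C(C)=C\[C@H](O[Si](C)(C)C(C)(C)C)[C@@H]1C(C)=C
F6 | step 15 | C8,C12-diol | O[C@H]1C[C@@]2(C)OC(=CC2=O)/C(C)=C\[C@H](O[Si](C)(C)C(C)(C)C)[C@@H]1C(=C)CO
F7 | step 15 | O6-TBS ether of 23 | C=C1C(=O)O[C@H]2C[C@@]3(C)OC(=CC3=O)/C(C)=C\[C@H](O[Si](C)(C)C(C)(C)C)[C@H]12
F8 | step 10 | anti C6,C8-diol | C/C=C/[C@H](O)[C@H](C(C)=C)[C@@H](O)C[C@@](C)(O[Si](CC)(CC)CC)C(C)=O
F9 | step 13 | allylic chloride (C12–Cl) of oxepinone 19 | CC1=C[C@H](O[Si](C)(C)C(C)(C)C)[C@H](C(=C)CCl)[C@H](C[C@@](C)(O[Si](CC)(CC)CC)C(C)=O)OC1=O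
F10 | step 13 | C12 enal of oxepinone 19 | CC1=C[C@H](O[Si](C)(C)C(C)(C)C)[C@H](C(=C)C=O)[C@H](C[C@@](C)(O[Si](CC)(CC)CC)C(C)=O)OC1=O
F11 | step 16 | O6 but-2-ynoate of 23 | C=C1C(=O)O[C@H]2C[C@@]3(C)OC(=CC3=O)/C(C)=C\[C@H](OC(=O)C#CC)[C@H]12
F12 | step 16 | O6 2-(tributylstannyl)but-2-enoate of 23 (CH3 cis to the ester carbonyl) | C=C1C(=O)O[C@H]2C[C@@]3(C)OC(=CC3=O)/C(C)=C\[C@H](OC(=O)/C([Sn](CCCC)(CCCC)CCCC)=C\C)[C@H]12
F13 | step 3 | (2R)-2-hydroxy-N-methoxy-N,2-dimethylpent-4-enamide | C=CC[C@@](C)(O)C(=O)N(C)OC
F14 | step 3 | (2R)-N-methoxy-N,2-dimethyl-2-(triethylsilyloxy)pent-4-enamide | C=CC[C@@](C)(O[Si](CC)(CC)CC)C(=O)N(C)OC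
A1 | alternative 1 | metathesis precursor: 5-isopropenylfuranone and C6 vinyl carbinol angelate with ring C in place | C=C[C@H](OC(=O)/C(C)=C\C)[C@H]1[C@H](C[C@@]2(C)OC(C(C)=C)=CC2=O)OC(=O)C1=C
A2 | alternative 2 | C8 aldehyde and Z 2-(bromomethyl)enoate on the furanone | O=CC[C@@]1(C)OC(=CC1=O)/C(C)=C\[C@H](OC(=O)/C(C)=C\C)/C=C(\CBr)C(=O)OC
A3 | alternative 3 | C9 iodide with ring C in place and a 2-methyl-3(2H)-furanone (both C10 epimers) | CC1OC(=CC1=O)/C(C)=C\[C@H](O[Si](C)(C)C(C)(C)C)[C@H]2[C@H](CI)OC(=O)C2=C
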